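Reagent cannot enter the flask faster than 3.84 mM s⁻¹, the transfer rate with none dissolved, and my reckoning starts from that ceiling.

- spring: starting material 2.0 M; second substrate 0.200 equiv; gas 160 mM (held); time 50 min
- dawn: starting material 2.0 M; second substrate 0.300 equiv; gas 160 mM (held); time 50 min

    starting material + reagent → target (k1 = 0.058 L mol⁻¹ s⁻¹)
    second substrate + reagent → second product (k2 = 0.092 L mol⁻¹ s⁻¹)
    starting material + second substrate → cross product (k3 = 0.011 L mol⁻¹ s⁻¹)
    2 reagent → self-condensation product (k4 = 0.043 L mol⁻¹ s⁻¹)
    gas ⇌ reagent, rate k5*(csat - [reagent]) (k5 = 0.024 s⁻¹, csat = 160 mM)

1. which of these there is most of at the end, counted by the starting material in it, spring (target / cross product / starting material)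
2. which of these there is most of at the end, counted by the starting material in it, dawn (target / cross product / starting material)
3. the largest of these amounts at the end, in percent of the starting material charged, spring
4. the largest of these amounts at the end, in percent of the starting material charged, dawn

- a step written with two of one species runs at k times the square of its concentration and takes two of it each time
- at the start none of reagent is dissolved
- run time (spring): 50 min

I count what is lost, not what is made: starting material ends as target or cross product, so target is the fraction left once the cross product has taken its part. On the lowest rung of the ladder, in spring, dissolved reagent has a half-life of 0.10 min by the step to target alone, with the starting material at its charge, shorter than the 0.481 min half-time of transfer. So I set transfer in equal to use by the steps to target and second product, which gives c(reagent) = 21.7 mM at the charge.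

On the next rung, second substrate has two ways out in spring. Its half-life is 0.525 min with starting material, shorter than the 5.78 min with reagent at that level. The cross share, the fraction of second substrate lost to cross product, is the pace of the first way over the sum of both paces, a selectivity: 91.7% at the charge, which I hold over the short life of second substrate.

On the top rung, the ceiling could feed the whole charge of starting material in 8.68 min, which is less than the 50 min run but longer than the half-life of second substrate with starting material. So I estimate target as one minus cross share times equivalents: 81.7% in spring. With dawn's own share of 92.4%, it is 72.3% at dawn.

The forecast names target in spring and target at dawn, at 82% (80.5% to 83.5%) and 73.5% (71.5% to 75.5%), reasoning that “the dissolved reagent stays low while the starting material is abundant”. My figures are lower than the forecast's, by 0.30 percentage points in spring and by 1.2 points at dawn.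

The flask gives target at 82.2% in spring and target at 73.6% at dawn. Spring's target still reads 82.2% at 500 min. Spring's cross share prices the extra second substrate of dawn at 9.2 points of target, and the two flasks differ in target by 8.6 points.

Take spring with 0.80 M of starting material and the same equivalents: c(reagent) at the charge is 45.1 mM, the cross share 68.0%, and target 86.4%. That flask gives 88.2% target and 11.8% cross product.

The numbers are assumed; no experiment stands behind them.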